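The plan removes C9, tracing the hydroazulene back to a trans-hydrindan-10-one. C10 lies between quaternary C1 and methyl-bearing C8, so this ketone has a single enol. Its silyl ether takes up dibromocarbene across C10=C8 and the cyclopropane opens. In one operation this inserts C9, enlarges the six-membered ring to the seven-membered one, and delivers the C10 ketone with the C8=C9 alkene and its methyl in place. The precursor is the C10 triethylsilyl enol ether of a 1β-methyl-5αH-hydrindane bearing 4β-OSiEt3, 4α-isopropyl and 6α-OTBS. It is assembled by desymmetrising benzoin closure (C1), α-face hydroboration (C5, C6) and α-face isopropyl addition (C4). C10 follows by reduction and Mitsunobu inversion.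

Key step: step 12

Numbering: all bicyclic compounds carry daucane locants: C1 quaternary fusion carbon with CH3; C2, C3 cyclopentane CH2; C4 carbinol carbon; C5 fusion CH; C6, C7, C8, C10 in the larger ring. C9 is absent before step 12. β is the face of the C1 methyl and α the opposite face. TBS = SiMe2(t-Bu).

Assumption: the antipode of the aminoindanol-derived triazolium salt is chosen that gives (1S)-4; both antipodes are sold.

Design remark 1: a C5 enolate closing onto a C4 ketone is held by its three-atom tether on the face of C2 and would give the cis-hydrindane. The fusion hydrogen is therefore delivered to a C5=C6 alkene after ring closure.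

Design remark 2: hydride reaches C6 or C10 carbonyls anti to the axial C1 methyl, which gives β-alcohols. The 6α-oxygen is therefore made by hydroboration and the 10α-ester by inversion.

Step 1
Reactants: 1 2-methylcyclohexane-1,3-dione; 2 acrolein
Product: 3 3-(1-methyl-2,6-dioxocyclohexyl)propanal
Conditions: H2O, rt
Reagents that add atoms: acrolein C=CC=O
Why: Michael addition of the acidic 2-alkyl-1,3-dione to acrolein in water alkylates only the doubly activated carbon, and 3 is still achiral because its two ring carbonyls are enantiotopic.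

Step 2
Reactants: 3 3-(1-methyl-2,6-dioxocyclohexyl)propanal
Product: 4 cis-fused ketol (1S,5R)-5β-hydroxy-1β-methylhydrindane-4,10-dione
Conditions: aminoindanol-derived N-C6F5 triazolium BF4 salt (10 mol %), Et3N (10 mol %), toluene, rt
Reagents that add atoms: none
Why: Carbene-catalysed intramolecular crossed benzoin reaction in which the triazolylidene turns the aldehyde carbon C4 into an acyl-anion equivalent that adds in a 5-exo mode to one of the two enantiotopic ring carbonyls (C5), so the chiral catalyst fixes C1 by desymmetrisation and the three-atom tether forces the new 5-OH cis to the C1 methyl (C5 is erased in step 3).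

Step 3
Reactants: 4 cis-fused ketol
Product: 5 (1S)-1β-methylhydrind-5-ene-4,10-dione
Conditions: SOCl2, pyridine, 0 °C
Reagents that add atoms: none
Why: E2 dehydration of the tertiary alcohol through its chlorosulfite, regiochemically unambiguous because C1 is quaternary and C4 is a carbonyl carbon, so only C6 offers a β-hydrogen and the C5=C6 alkene forms in conjugation with C4=O while C1 is untouched.

Step 4
Reactants: 5 enedione
Product: 6 10,10-ethylenedioxy-1β-methylhydrind-5-en-4-one
Conditions: HOCH2CH2OH, p-TsOH·H2O, 4 Å MS, rt
Reagents that add atoms: ethylene glycol OCCO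
Why: Chemoselective acid-catalysed ketalisation of the saturated C10 ketone, the conjugated C4 carbonyl being deactivated as is standard for angular-methyl bicyclic enediones, and short contact at room temperature avoids alkene migration.

Step 5
Reactants: 6 ketal enone
Product: 7 10,10-ethylenedioxy-1β-methylhydrind-5-en-4β-ol
Conditions: NaBH4, CeCl3·7H2O, MeOH, −20 °C
Reagents that add atoms: none
Why: Luche reduction secures 1,2-reduction of the s-cis enone with hydride entering anti to the pseudoaxial C1 methyl (4β-OH), a temporary stereocentre that is removed in step 8 and only keeps C4 inert to borane and small on the α face.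

Step 6
Reactants: 7 allylic alcohol
Product: 9 trans-fused 10,10-ethylenedioxy-1β-methyl-5αH-hydrindane-4β,6α-diol, via C6 alkylborane 8 (not isolated)
Conditions: BH3·THF, THF, 0 °C → rt; NaOH, H2O2, 0 °C
Reagents that add atoms: borane B (boron in 8 only); hydrogen peroxide OO
Why: Hydroboration–oxidation in which boron goes to the less substituted C6 and hydrogen to C5 in a syn addition on the α face, the β face being closed by the pseudoaxial C1 methyl and the 4β-boryloxy group (the facial rule known from Δ5-steroids), so 5α-H (trans fusion) and 6α-OH are set together and the C–B bond is oxidised with retention.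

Step 7
Reactants: 9 diol
Product: 10 6α-TBS ether of diol 9 (4β-OH free)
Conditions: TBSCl (1 equiv), imidazole, DMF, 0 °C
Reagents that add atoms: tert-butyldimethylsilyl chloride CC(C)(C)[Si](C)(C)Cl
Why: Selective silylation of the open equatorial 6α-hydroxyl, the 4β-hydroxyl being cis to C6 and 1,3-syn to the angular methyl and therefore much slower.

Step 8
Reactants: 10 mono-TBS ether
Product: 11 6α-(TBSO)-10,10-ethylenedioxy-1β-methyl-5αH-hydrindan-4-one
Conditions: Dess–Martin periodinane, NaHCO3, CH2Cl2, 0 °C → rt
Reagents that add atoms: none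
Why: Dess–Martin oxidation under bicarbonate buffer is neutral enough to leave the epimerisable 5α-H and the β-silyloxy group of the new ketone untouched.

Step 9
Reactants: 11 C4 ketone; 12 isopropylmagnesium chloride
Product: 14 4β-hydroxy-4α-isopropyl-6α-(TBSO)-1β-methyl-5αH-hydrindan-10-one, via ketal carbinol 13 (not isolated)
Conditions: i-PrMgCl, CeCl3, THF, −78 → −20 °C; 2 M HCl, rt
Reagents that add atoms: isopropylmagnesium chloride CC(C)[Mg]Cl; water O
Why: Organocerium 1,2-addition, whose low basicity suppresses enolisation, β-elimination and β-hydride transfer, attacks C4 from the α face anti to the angular methyl that sits 1,3 over the β face of the cyclopentanone and so gives 4β-OH/4α-isopropyl, after which the acidic quench hydrolyses the dioxolane.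

Step 10
Reactants: 14 hydroxy ketone; 15 iodomethane
Product: 17 8-methyl derivative of 14 (either C8 epimer), via dilithio enolate 16 (not isolated)
Conditions: LiN(i-Pr)2 (2.2 equiv), THF, −78 °C; MeI, −78 → −30 °C
Reagents that add atoms: iodomethane CI; lithium diisopropylamide [Li+].CC(C)[N-]C(C)C (lithium in 16 only)
Why: Kinetic enolate alkylation that can occur only at C8 because C1 is quaternary, the hindered tertiary lithium alkoxide is not methylated at low temperature, and the C8 configuration is irrelevant since it becomes sp2 in step 11.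

Step 11
Reactants: 17 8-methyl ketone
Product: 18 C10 triethylsilyl enol ether (C10=C8) of the trans-hydrindanone bearing 4β-OSiEt3 plus 4α-isopropyl plus 6α-OTBS
Conditions: Et3SiOTf, Et3N, CH2Cl2, 0 °C → reflux
Reagents that add atoms: triethylsilyl triflate CC[Si](CC)(CC)OS(=O)(=O)C(F)(F)F
Why: Soft enolisation with silyl triflate and amine converts both C8 epimers into the only possible enol ether and caps the tertiary C4 hydroxyl in the same flask, SiEt3 being preferred to SiMe3 because it resists alkoxide far better while staying small.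

Step 12
Reactants: 18 enol silane; 19 bromoform
Product: 21 9-bromo-hydroazulen-10-one (C8=C9) bearing 4β-OSiEt3 plus 4α-isopropyl plus 6α-OTBS, via dibromocyclopropane 20 (not isolated)
Conditions: CHBr3 (5 equiv), KOC(CH3)3 (6 equiv), pentane, −30 → 0 °C; filter; pyridine, toluene, 80 °C
Reagents that add atoms: bromoform BrC(Br)Br
Why: KOC(CH3)3 deprotonates CHBr3 and α-elimination of bromide gives singlet CBr2, which adds in a concerted [2+1] manner to the only electron-rich alkene, the C10=C8 enol ether, from the α face anti to the pseudoaxial C1 methyl and so forms C9–C10 and C9–C8 (20). On warming, the bromide endo to the six-membered ring departs while the C8–C10 bond breaks in a disrotatory two-electron cyclopropyl-to-allyl opening pushed by the silyloxy oxygen, and loss of the silyl group from the 2-bromo oxyallyl cation leaves enone 21. The closest known reaction type is the one-carbon homologation of cyclic ketones through dihalocarbene adducts of their silyl enol ethers to 2-halocycloalk-2-enones. The seven-membered ring is thus made by ring enlargement and not by cyclisation (cheletropic addition, then electrocyclic cleavage of the shared bond of the bicyclo[4.1.0]heptane). No lasting stereocentre is created, since C8 and C10 of 20 return to sp2, and C1, C4, C5 and C6 are not touched. The step needs regiocontrol, secured because quaternary C1 allows only the C10=C8 enol ether, and chemoselectivity, secured by capping both hydroxyls and by SiEt3, which withstands alkoxide long enough for the small electrophilic carbene to reach the crowded alkene.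

Step 13
Reactants: 21 bromoenone
Product: 22 9-bromo-10β-alcohol
Conditions: NaBH4, CeCl3·7H2O, MeOH–THF, −40 °C
Reagents that add atoms: none
Why: Luche 1,2-reduction in which hydride adds to C10 anti to the pseudoaxial C1 methyl, as in 12-oxo steroids, and gives the pseudoequatorial 10β-alcohol, the epimer that step 15 inverts.

Step 14
Reactants: 22 bromo alcohol
Product: 24 10β-allylic alcohol (C8=C9; 4β-OSiEt3; 6α-OTBS), via C9 vinyllithium 23 (not isolated)
Conditions: t-BuLi (3.3 equiv), THF, −78 °C; MeOH
Reagents that add atoms: tert-butyllithium [Li]C(C)(C)C (lithium in 23 only)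
Why: Bromine–lithium exchange on the vinyl bromide after deprotonation of the hydroxyl, followed by protonation, removes the halogen without touching the silyl ethers or any stereocentre.

Step 15
Reactants: 24 10β-allylic alcohol; 25 angelic acid
Product: 26 10α-angelate (4β-OSiEt3; 6α-OTBS)
Conditions: angelic acid, PPh3, DIAD, toluene, 0 °C → rt
Reagents that add atoms: angelic acid C/C=C(/C)C(=O)O
Why: Mitsunobu esterification in which angelate displaces the allylic oxyphosphonium group at C10 by SN2 from the open α face anti to the C1 methyl (inversion next to a quaternary carbon is known for 17β-hydroxy steroids) and so sets 10α, and the Z alkene survives because the acid acts as nucleophile and is never activated at its acyl carbon.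

Step 16
Reactants: 26 bis-silyl angelate
Product: 27 10α-angeloyloxy-dauc-8-ene-4β,6α-diol
Conditions: HF·pyridine, pyridine, THF, 0 °C → rt
Reagents that add atoms: none
Why: Fluoride-driven cleavage of both silyl ethers under buffered conditions that spare the allylic ester, the Z alkene and the tertiary alcohol.

Step 17
Reactants: 27 diol; 28 3,4-dimethoxybenzoyl chloride
Product: 29 target CNP0142353.1
Conditions: 3,4-(MeO)2C6H3COCl, Et3N, DMAP, CH2Cl2, rt
Reagents that add atoms: 3,4-dimethoxybenzoyl chloride COc1ccc(cc1OC)C(=O)Cl
Why: DMAP-catalysed acylation takes only the secondary 6α-hydroxyl, because the tertiary 4β-hydroxyl flanked by isopropyl is inert under these conditions, with retention at C6.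

Compound list
1 | 2-methylcyclohexane-1,3-dione | CC1C(=O)CCCC1=O | starting material
2 | acrolein | C=CC=O | starting material
3 | 3-(1-methyl-2,6-dioxocyclohexyl)propanal | CC1(CCC=O)C(=O)CCCC1=O | intermediate
4 | (1S,5R)-5β-hydroxy-1β-methylhydrindane-4,10-dione, cis-fused | O=C1CCC[C@@]2(O)[C@]1(C)CCC2=O | intermediate
5 | (1S)-1β-methylhydrind-5-ene-4,10-dione | O=C1CCC=C2[C@]1(C)CCC2=O | intermediate
6 | 10,10-ethylenedioxy-1β-methylhydrind-5-en-4-one | C12(OCCO1)CCC=C3[C@]2(C)CCC3=O | intermediate
7 | 10,10-ethylenedioxy-1β-methylhydrind-5-en-4β-ol | C12(OCCO1)CCC=C3[C@]2(C)CC[C@@H]3O | intermediate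
8 | 6α-boryl-4β-boryloxy-5αH-hydrindane 10-ketal (not isolated) | C12(OCCO1)CC[C@H](B)[C@@H]3[C@]2(C)CC[C@@H]3OB | intermediate
9 | 10,10-ethylenedioxy-1β-methyl-5αH-hydrindane-4β,6α-diol | C12(OCCO1)CC[C@H](O)[C@@H]3[C@]2(C)CC[C@@H]3O | intermediate
10 | 6α-TBS ether of 9 | C12(OCCO1)CC[C@H](O[Si](C)(C)C(C)(C)C)[C@@H]3[C@]2(C)CC[C@@H]3O | intermediate
11 | 6α-(TBSO)-10,10-ethylenedioxy-1β-methyl-5αH-hydrindan-4-one | C12(OCCO1)CC[C@H](O[Si](C)(C)C(C)(C)C)[C@@H]3[C@]2(C)CCC3=O | intermediate
12 | isopropylmagnesium chloride | CC(C)[Mg]Cl | starting material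
13 | 4β-hydroxy-4α-isopropyl 10-ketal (not isolated, drawn as the alcohol) | C12(OCCO1)CC[C@H](O[Si](C)(C)C(C)(C)C)[C@@H]3[C@]2(C)CC[C@@]3(O)C(C)C | intermediate
14 | 4β-hydroxy-4α-isopropyl-6α-(TBSO)-1β-methyl-5αH-hydrindan-10-one | O=C1CC[C@H](O[Si](C)(C)C(C)(C)C)[C@@H]2[C@]1(C)CC[C@@]2(O)C(C)C | intermediate
15 | iodomethane | CI | starting material
16 | C10 lithium enolate, C4 lithium alkoxide of 14 (not isolated) | [Li]OC1=CC[C@H](O[Si](C)(C)C(C)(C)C)[C@@H]2[C@]1(C)CC[C@@]2(O[Li])C(C)C | intermediate
17 | 8-methyl derivative of 14, C8 epimers | O=C1C(C)C[C@H](O[Si](C)(C)C(C)(C)C)[C@@H]2[C@]1(C)CC[C@@]2(O)C(C)C | intermediate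
18 | C10 triethylsilyl enol ether, 4β-OSiEt3, 6α-OTBS (key-step precursor) | CC[Si](CC)(CC)OC1=C(C)C[C@H](O[Si](C)(C)C(C)(C)C)[C@@H]2[C@]1(C)CC[C@@]2(O[Si](CC)(CC)CC)C(C)C | intermediate
19 | bromoform | BrC(Br)Br | starting material
20 | 9,9-dibromo-8,10-cyclopropane, CBr2 on the α face (not isolated) | CC[Si](CC)(CC)O[C@]12[C@](C)(C1(Br)Br)C[C@H](O[Si](C)(C)C(C)(C)C)[C@@H]3[C@]2(C)CC[C@@]3(O[Si](CC)(CC)CC)C(C)C | intermediate
21 | 9-bromo-hydroazulen-10-one, C8=C9 (key-step product) | O=C1C(Br)=C(C)C[C@H](O[Si](C)(C)C(C)(C)C)[C@@H]2[C@]1(C)CC[C@@]2(O[Si](CC)(CC)CC)C(C)C | intermediate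
22 | 9-bromo-10β-alcohol | O[C@H]1C(Br)=C(C)C[C@H](O[Si](C)(C)C(C)(C)C)[C@@H]2[C@]1(C)CC[C@@]2(O[Si](CC)(CC)CC)C(C)C | intermediate
23 | C9 vinyllithium, C10 lithium alkoxide (not isolated) | [Li]O[C@H]1C([Li])=C(C)C[C@H](O[Si](C)(C)C(C)(C)C)[C@@H]2[C@]1(C)CC[C@@]2(O[Si](CC)(CC)CC)C(C)C | intermediate
24 | 10β-allylic alcohol | O[C@H]1C=C(C)C[C@H](O[Si](C)(C)C(C)(C)C)[C@@H]2[C@]1(C)CC[C@@]2(O[Si](CC)(CC)CC)C(C)C | intermediate
25 | angelic acid, (Z)-2-methylbut-2-enoic acid | C/C=C(/C)C(=O)O | starting material
26 | 10α-angelate, 4β-OSiEt3, 6α-OTBS | C/C=C(/C)C(=O)O[C@@H]1C=C(C)C[C@H](O[Si](C)(C)C(C)(C)C)[C@@H]2[C@]1(C)CC[C@@]2(O[Si](CC)(CC)CC)C(C)C | intermediate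
27 | 10α-angeloyloxy-dauc-8-ene-4β,6α-diol | C/C=C(/C)C(=O)O[C@@H]1C=C(C)C[C@H](O)[C@@H]2[C@]1(C)CC[C@@]2(O)C(C)C | intermediate
28 | 3,4-dimethoxybenzoyl chloride | COc1ccc(cc1OC)C(=O)Cl | starting material
29 | CNP0142353.1, 10α-angeloyloxy-6α-veratroyloxy-dauc-8-en-4β-ol | C/C=C(/C)C(=O)O[C@@H]1C=C(C)C[C@H](OC(=O)c2ccc(OC)c(OC)c2)[C@@H]2[C@]1(C)CC[C@@]2(O)C(C)C | target

Total step count: 17. Longest linear sequence: 17 steps (from 1).

Steps most likely to fail

Step 12.
- What may go wrong: capture of the carbene by the tetrasubstituted enol ether beside C1 may be slower than carbene decay and alkoxide-induced desilylation. Base may also attack the bromoenone once it forms.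
- Fallback (sets out from 18, returns at 24, same disconnection): the carbenoid from Et2Zn and CH2I2 (Simmons–Smith cyclopropanation) gives the silyloxycyclopropane F1. FeCl3 in DMF cleaves the C8–C10 bond by one-electron oxidation (Saegusa ring enlargement) and traps the tertiary C8 radical as the β-chloro ketone F2. NaOAc in hot MeOH eliminates HCl to the bromine-free enone F3. Luche reduction as in step 13 then gives 24, so steps 13 and 14 are replaced.

Step 15.
- What may go wrong: displacement at the allylic but neopentyl C10 may be so slow with a weak acid that elimination to a diene, attack at C8, or ionisation with loss of stereochemical fidelity takes over.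
- Fallback (sets out from 24, returns at 26): inversion and ester formation are separated. Mitsunobu inversion with the much more acidic 4-nitrobenzoic acid gives the 10α-(4-nitrobenzoate) F4, and K2CO3 in MeOH frees the 10α-alcohol F5. The angelate is then made by acyl transfer to this alcohol from the mixed anhydride of angelic acid and 2,4,6-trichlorobenzoyl chloride (Yamaguchi esterification, Et3N, toluene), which gives 26.

Step 9.
- What may go wrong: the branched nucleophile may act as a base or hydride donor towards the hindered ketone. That would cause epimerisation at C5, loss of the β-silyloxy group or simple reduction.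
- Fallback (sets out from 11, returns at 13 and then 14): 2-propenylmagnesium bromide with CeCl3, a flatter sp2 nucleophile with no β-hydrogen to transfer, gives the isopropenyl carbinol F6. Hydrogenation of its 1,1-disubstituted alkene (H2, RhCl(PPh3)3) gives 13, which 2 M HCl converts into 14.

Further compounds
F1 | step 12 | 10-triethylsilyloxy-8,10-cyclopropane, CH2 on the α face | CC[Si](CC)(CC)O[C@]12[C@](C)(C1)C[C@H](O[Si](C)(C)C(C)(C)C)[C@@H]3[C@]2(C)CC[C@@]3(O[Si](CC)(CC)CC)C(C)C
F2 | step 12 | 8-chloro-8-methyl-hydroazulan-10-one | O=C1CC(C)(Cl)C[C@H](O[Si](C)(C)C(C)(C)C)[C@@H]2[C@]1(C)CC[C@@]2(O[Si](CC)(CC)CC)C(C)C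
F3 | step 12 | hydroazul-8-en-10-one without bromine | O=C1C=C(C)C[C@H](O[Si](C)(C)C(C)(C)C)[C@@H]2[C@]1(C)CC[C@@]2(O[Si](CC)(CC)CC)C(C)C
F4 | step 15 | 10α-(4-nitrobenzoate) | O=C(O[C@@H]1C=C(C)C[C@H](O[Si](C)(C)C(C)(C)C)[C@@H]2[C@]1(C)CC[C@@]2(O[Si](CC)(CC)CC)C(C)C)c3ccc(cc3)[N+](=O)[O-]
F5 | step 15 | 10α-allylic alcohol | O[C@@H]1C=C(C)C[C@H](O[Si](C)(C)C(C)(C)C)[C@@H]2[C@]1(C)CC[C@@]2(O[Si](CC)(CC)CC)C(C)C
F6 | step 9 | 4β-hydroxy-4α-isopropenyl 10-ketal | C12(OCCO1)CC[C@H](O[Si](C)(C)C(C)(C)C)[C@@H]3[C@]2(C)CC[C@@]3(O)C(C)=C
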